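**Retrosynthetic overview**
1. The target is an achiral tridepside A–B–C. The plan rests on ring B, a 2,4-dihydroxy-6-methylbenzoyl unit whose carboxyl carbon is bound to O-4 of ring C. This carbonyl, the six ring carbons and the methyl group make up one unbranched eight-carbon 1,3,5,7-oxygenated chain.
2. Late cuts: hydrogenolysis frees the ring C acid and 2-OH. The A–B ester is cut between the ring A carbonyl and O-4 of ring B, giving 2,3,4-trimethoxy-6-methylbenzoic acid 18 and didepside resorcinol 14.
3. Key cut: ring B of 14 is unfolded at its C-1/C-6 bond (chain C-2/C-7) to an aryl 3,5,7-trioxooctanoate. The ester C–O bond of that chain is then cut to an acylketene and ring C phenol 10, and the ketene is stored as diketo-dioxinone 5.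
4. Compound 5 comes from 2,2,6-trimethyl-1,3-dioxin-4-one by two chain-end acylations, 10 from orsellinic acid, and 18 from 3,4,5-trimethoxytoluene.
5. Ring order: rings A and C are bought as arenes. Ring B is the only ring built, and it is built on the oxygen of ring C.

Key step: step 7

Remark: the target has no stereocentre and its aryl ester bonds rotate freely, so it is one achiral compound and no enantiocontrol is needed.

**Step 1**
Reactants: 1 2,2,6-trimethyl-4H-1,3-dioxin-4-one
Product: 3 2,2-dimethyl-6-(2-oxopropyl)-4H-1,3-dioxin-4-one (keto-dioxinone), via lithium dienolate 2 (not isolated)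
Conditions: LiHMDS (1.05 equiv), THF, −78 °C; AcCl (0.5 equiv), −78 → −20 °C; 1 M HCl
Reagents that add atoms: acetyl chloride, CC(=O)Cl
Why: Deprotonation of the 6-methyl group gives the vinylogous ester dienolate 2, which should undergo γ-selective C-acylation by the acid chloride (vinylogous Claisen-type acylation); the enolate is used in twofold amount because the more acidic product consumes one equivalent.

**Step 2**
Reactants: 3 2,2-dimethyl-6-(2-oxopropyl)-4H-1,3-dioxin-4-one
Product: 5 6-(2,4-dioxopentyl)-2,2-dimethyl-4H-1,3-dioxin-4-one (diketo-dioxinone), via dilithium dianion 4 (not isolated)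
Conditions: LDA (2.2 equiv), THF, −78 → −40 °C; MeC(O)N(OMe)Me, −40 °C; 1 M HCl to pH 3, 0 °C
Reagents that add atoms: N-methoxy-N-methylacetamide, CC(=O)N(C)OC
Why: In dianion 4 the carbanion formed last, at the former ketone methyl, is the most nucleophilic site (dianion Claisen-type acylation), and the N-methoxy-N-methylamide keeps the adduct as a chelated tetrahedral species until the acid quench, so over-acylation should not occur.

**Step 3**
Reactants: 6 orsellinic acid (2,4-dihydroxy-6-methylbenzoic acid)
Product: 7 benzyl 2,4-dihydroxy-6-methylbenzoate (benzyl orsellinate)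
Conditions: BnBr (1.05 equiv), KHCO3, DMF, rt
Reagents that add atoms: benzyl bromide, BrCc1ccccc1
Why: Bicarbonate ionises only the carboxylic acid, so SN2 alkylation of the carboxylate should give the ester with both phenols untouched, and room temperature avoids decarboxylation of the acid.

**Step 4**
Reactants: 7 benzyl 2,4-dihydroxy-6-methylbenzoate
Product: 8 benzyl 4-(allyloxy)-2-hydroxy-6-methylbenzoate
Conditions: allyl bromide (1.05 equiv), K2CO3 (1.1 equiv), acetone, reflux
Reagents that add atoms: allyl bromide, C=CCBr
Why: Williamson etherification with one equivalent of halide should take place only at the exposed, more acidic 4-OH, because the 2-OH is hydrogen-bonded to the ester carbonyl and shielded by it.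

**Step 5**
Reactants: 8 benzyl 4-(allyloxy)-2-hydroxy-6-methylbenzoate
Product: 9 benzyl 4-(allyloxy)-2-(benzyloxy)-6-methylbenzoate
Conditions: BnBr (1.5 equiv), K2CO3, cat. KI, DMF, 60 °C
Reagents that add atoms: benzyl bromide, BrCc1ccccc1
Why: Williamson etherification under more forcing conditions (dipolar aprotic solvent, heat, excess halide) breaks the chelate and benzylates the one remaining hydroxyl, while the allyl ether and the hindered benzyl ester are inert and the temperature is far below that of a Claisen rearrangement.

**Step 6**
Reactants: 9 benzyl 4-(allyloxy)-2-(benzyloxy)-6-methylbenzoate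
Product: 10 benzyl 2-(benzyloxy)-4-hydroxy-6-methylbenzoate (ring C phenol)
Conditions: Pd(PPh3)4 (5 mol %), morpholine (5 equiv), THF, rt
Reagents that add atoms: none
Why: In this Tsuji–Trost deallylation Pd(0) ionises the aryl allyl ether to a π-allyl complex and an ester-stabilised phenoxide, and morpholine takes up the allyl group, while the benzyl ether and benzyl ester do not react with Pd(0).

**Step 7**
Reactants: 5 6-(2,4-dioxopentyl)-2,2-dimethyl-4H-1,3-dioxin-4-one; 10 benzyl 2-(benzyloxy)-4-hydroxy-6-methylbenzoate
Product: 14 benzyl 2-(benzyloxy)-4-[(2,4-dihydroxy-6-methylbenzoyl)oxy]-6-methylbenzoate (didepside resorcinol), via acylketene 11 (not isolated), via triketo aryl ester 12 (not isolated), via aldol carbinol 13 (not isolated)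
Conditions: 10 in PhMe (concentrated), 110 °C, slow addition of 5 (1.3 equiv); cool; Cs2CO3, THF, 0 °C → rt; then HCl (4 M in dioxane), rt
Reagents that add atoms: none
Why: Heating 5 triggers a retro-hetero-Diels–Alder reaction that expels acetone and leaves acylketene 11, and the single free hydroxyl of 10 adds to the ketene carbon through a hydrogen-bonded six-centre transition state, so the B–C depside C(=O)–O bond forms as triketo ester 12 without a coupling reagent and before the two ortho substituents that would hinder this carbonyl exist. The closest known chemistry is the thermolysis of diketo-dioxinones with alcohols followed by aldol aromatisation to resorcylates, together with the established thermal acetoacetylation of phenols by 1. Carbonate then interconverts the enolates of 12 and ring B closes when C-2 attacks the C-7 methyl ketone, a 6-(enolendo)-exo-trig aldol addition that is allowed for six-membered rings and gives carbinol 13, after which acid completes the loss of water and enolisation of the two ring ketones delivers the arene irreversibly. No stereocentre has to be controlled, since the two that appear in 13 are erased on aromatisation. The step needs folding selectivity: the C-4 and C-6 methylenes are more acidic than C-2, but their carbon enolates reach a ketone only through four-membered rings, so the real competitors are attack of C-6 or of the C-5 enol oxygen on the aryl ester carbonyl (Claisen or pyrone closure with loss of the aryloxide) and C-8 to C-3 aldol closure, which needs the least accessible methyl enolate. The aldol path should be favoured by the unhindered methyl ketone acceptor, by a weak base at or below room temperature, by strict exclusion of alcohols and water that would cleave the activated aryl ester, and by slow addition of 5 to hot concentrated 10, which keeps the phenol in large excess over the ketene and so suppresses its self-cyclisation.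

**Step 8**
Reactants: 15 3,4,5-trimethoxytoluene
Product: 17 2,3,4-trimethoxy-6-methylbenzaldehyde, via aryl iminium salt 16 (not isolated)
Conditions: POCl3 (1.3 equiv), DMF, 0 → 80 °C; then ice-water
Reagents that add atoms: N,N-dimethylformamide, CN(C)C=O; water, O
Why: In this Vilsmeier–Haack formylation the two free ring positions are equivalent by symmetry and each is activated by one ortho and one para methoxy group, so a single aldehyde should result after hydrolysis of iminium salt 16.

**Step 9**
Reactants: 17 2,3,4-trimethoxy-6-methylbenzaldehyde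
Product: 18 2,3,4-trimethoxy-6-methylbenzoic acid
Conditions: NaClO2, NaH2PO4, 2-methyl-2-butene (excess), t-BuOH/H2O, rt
Reagents that add atoms: sodium chlorite, [Na+].[O-]Cl=O
Why: The Pinnick oxidation converts the hindered aldehyde to the acid under buffered conditions, and the alkene scavenges hypochlorous acid so that the electron-rich ring should not be chlorinated.

**Step 10**
Reactants: 18 2,3,4-trimethoxy-6-methylbenzoic acid; 14 benzyl 2-(benzyloxy)-4-[(2,4-dihydroxy-6-methylbenzoyl)oxy]-6-methylbenzoate
Product: 20 benzyl 2-(benzyloxy)-4-{[2-hydroxy-6-methyl-4-(2,3,4-trimethoxy-6-methylbenzoyloxy)benzoyl]oxy}-6-methylbenzoate (protected tridepside), via mixed trifluoroacetic anhydride 19 (not isolated)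
Conditions: (CF3CO)2O (2 equiv), PhMe, 0 °C → rt; aq. NaHCO3 work-up
Reagents that add atoms: none
Why: In this mixed-anhydride depside esterification 19 transfers its acyl group with acylium character, stabilised by the ortho and para methoxy groups, which offsets the double ortho substitution, and only the unchelated 4-OH of ring B should be acylated because the 2-OH is locked in a hydrogen bond to the B–C ester carbonyl.

**Step 11**
Reactants: 20 protected tridepside
Product: 21 2-hydroxy-4-{[2-hydroxy-6-methyl-4-(2,3,4-trimethoxy-6-methylbenzoyloxy)benzoyl]oxy}-6-methylbenzoic acid (target, CNP0332884.0)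
Conditions: H2 (1 atm), 10 % Pd/C, EtOAc, rt
Reagents that add atoms: none
Why: Catalytic hydrogenolysis cleaves the benzylic C–O bonds of the ester and the ether in one operation, while the two aryl ester links and the methyl ethers are inert, and a non-alcoholic solvent at room temperature avoids depside alcoholysis and decarboxylation.

**Compound list**
1 | 2,2,6-trimethyl-4H-1,3-dioxin-4-one | CC1=CC(=O)OC(C)(C)O1 | starting material
2 | lithium 2,2-dimethyl-6-methylidene-1,3-dioxin-4-olate (dienolate of 1) | C=C1C=C([O-])OC(C)(C)O1.[Li+] | intermediate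
3 | 2,2-dimethyl-6-(2-oxopropyl)-4H-1,3-dioxin-4-one | CC(=O)CC1=CC(=O)OC(C)(C)O1 | intermediate
4 | dilithium dianion of 3 | C=C([O-])C=C1C=C([O-])OC(C)(C)O1.[Li+].[Li+] | intermediate
5 | 6-(2,4-dioxopentyl)-2,2-dimethyl-4H-1,3-dioxin-4-one | CC(=O)CC(=O)CC1=CC(=O)OC(C)(C)O1 | intermediate
6 | orsellinic acid (2,4-dihydroxy-6-methylbenzoic acid) | Cc1cc(O)cc(O)c1C(=O)O | starting material
7 | benzyl 2,4-dihydroxy-6-methylbenzoate | Cc1cc(O)cc(O)c1C(=O)OCc1ccccc1 | intermediate
8 | benzyl 4-(allyloxy)-2-hydroxy-6-methylbenzoate | C=CCOc1cc(C)c(C(=O)OCc2ccccc2)c(O)c1 | intermediate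
9 | benzyl 4-(allyloxy)-2-(benzyloxy)-6-methylbenzoate | C=CCOc1cc(C)c(C(=O)OCc2ccccc2)c(OCc2ccccc2)c1 | intermediate
10 | benzyl 2-(benzyloxy)-4-hydroxy-6-methylbenzoate | Cc1cc(O)cc(OCc2ccccc2)c1C(=O)OCc1ccccc1 | intermediate
11 | 3,5,7-trioxooct-1-en-1-one (acylketene) | CC(=O)CC(=O)CC(=O)C=C=O | intermediate
12 | 3-(benzyloxy)-4-(benzyloxycarbonyl)-5-methylphenyl 3,5,7-trioxooctanoate | CC(=O)CC(=O)CC(=O)CC(=O)Oc1cc(C)c(C(=O)OCc2ccccc2)c(OCc2ccccc2)c1 | intermediate
13 | 3-(benzyloxy)-4-(benzyloxycarbonyl)-5-methylphenyl 2-hydroxy-2-methyl-4,6-dioxocyclohexane-1-carboxylate (mixture of stereoisomers, erased on aromatisation) | CC1(O)CC(=O)CC(=O)C1C(=O)Oc1cc(C)c(C(=O)OCc2ccccc2)c(OCc2ccccc2)c1 | intermediate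
14 | benzyl 2-(benzyloxy)-4-[(2,4-dihydroxy-6-methylbenzoyl)oxy]-6-methylbenzoate | Cc1cc(O)cc(O)c1C(=O)Oc1cc(C)c(C(=O)OCc2ccccc2)c(OCc2ccccc2)c1 | intermediate
15 | 3,4,5-trimethoxytoluene | COc1cc(C)cc(OC)c1OC | starting material
16 | N,N-dimethyl-(2,3,4-trimethoxy-6-methylbenzylidene)iminium dichlorophosphate | COc1cc(C)c(C=[N+](C)C)c(OC)c1OC.[O-]P(=O)(Cl)Cl | intermediate
17 | 2,3,4-trimethoxy-6-methylbenzaldehyde | COc1cc(C)c(C=O)c(OC)c1OC | intermediate
18 | 2,3,4-trimethoxy-6-methylbenzoic acid | COc1cc(C)c(C(=O)O)c(OC)c1OC | intermediate
19 | 2,3,4-trimethoxy-6-methylbenzoic trifluoroacetic anhydride | COc1cc(C)c(C(=O)OC(=O)C(F)(F)F)c(OC)c1OC | intermediate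
20 | benzyl 2-(benzyloxy)-4-{[2-hydroxy-6-methyl-4-(2,3,4-trimethoxy-6-methylbenzoyloxy)benzoyl]oxy}-6-methylbenzoate | COc1cc(C)c(C(=O)Oc2cc(C)c(C(=O)Oc3cc(C)c(C(=O)OCc4ccccc4)c(OCc4ccccc4)c3)c(O)c2)c(OC)c1OC | intermediate
21 | 2-hydroxy-4-{[2-hydroxy-6-methyl-4-(2,3,4-trimethoxy-6-methylbenzoyloxy)benzoyl]oxy}-6-methylbenzoic acid | COc1cc(C)c(C(=O)Oc2cc(C)c(C(=O)Oc3cc(C)c(C(=O)O)c(O)c3)c(O)c2)c(OC)c1OC | target

**Total step count:** 11
**Longest linear sequence:** 7 steps (6 → 7 → 8 → 9 → 10 → 14 → 20 → 21)

**Steps most likely to fail**

**First, step 7.**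
- Risk: the ester-deactivated phenol is a weak nucleophile, so cyclisation of the ketene onto its own enol oxygen may outrun the bimolecular capture. Prolonged heating may also reverse the capture. Under base, expulsion of the aryloxide from the activated ester (by lactonisation, Claisen closure or elimination back to the ketene) may compete with the aldol closure.
- Fallback: it sets out from 6 and 10 and returns at 14. It gives up ring construction and makes the B–C ester by conventional acyl activation of a preformed ring B.
- Route: orsellinic acid 6 would be fully allylated (allyl bromide, K2CO3, DMF) to allyl 2,4-bis(allyloxy)-6-methylbenzoate F1. Saponification (KOH, aqueous EtOH, reflux) would give 2,4-bis(allyloxy)-6-methylbenzoic acid F2. Coupling to phenol 10 with trifluoroacetic anhydride in toluene would give benzyl 4-{[2,4-bis(allyloxy)-6-methylbenzoyl]oxy}-2-(benzyloxy)-6-methylbenzoate F3. Both allyl ethers would then be removed with Pd(PPh3)4 and morpholine, which leaves the benzyl groups in place and delivers 14.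

**Second, step 2.**
- Risk: the second deprotonation may be incomplete, and proton transfer from the enolisable acetamide to the basic dianion may replace addition. The product may also aromatise prematurely on contact with base or silica during isolation.
- Fallback: it sets out from 1 and returns at 5. It replaces dianion chemistry by acylation of a stabilised magnesium enolate.
- Route: the lithium dienolate of 1 would be acylated with allyl 3-chloro-3-oxopropanoate to give allyl 4-(2,2-dimethyl-4-oxo-4H-1,3-dioxin-6-yl)-3-oxobutanoate F4. This would be C-acetylated between its ester and ketone (AcCl, MgCl2, pyridine, CH2Cl2) to give allyl 2-acetyl-4-(2,2-dimethyl-4-oxo-4H-1,3-dioxin-6-yl)-3-oxobutanoate F5. Treatment with Pd(PPh3)4 and morpholine would then remove the allyl ester and decarboxylate under near-neutral conditions to give 5.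

**Third, step 10.**
- Risk: acyl transfer from the doubly ortho-substituted donor may be slow. Site selectivity between the 4-OH and the chelated 2-OH may erode, and acid-promoted acyl exchange may occur at the existing B–C ester.
- Fallback: it sets out from 18 and 14 and returns at 20. It moves the selectivity from the electrophile to the nucleophile.
- Route: acid 18 would be converted with oxalyl chloride and catalytic DMF to the isolated 2,3,4-trimethoxy-6-methylbenzoyl chloride F6. One equivalent of K2CO3 in acetone would ionise only the more acidic, unchelated 4-OH of 14, and this phenoxide would attack F6 under acid-free conditions to give 20.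

**Further compounds**
F1 | step 7 | allyl 2,4-bis(allyloxy)-6-methylbenzoate | C=CCOC(=O)c1c(C)cc(OCC=C)cc1OCC=C
F2 | step 7 | 2,4-bis(allyloxy)-6-methylbenzoic acid | C=CCOc1cc(C)c(C(=O)O)c(OCC=C)c1
F3 | step 7 | benzyl 4-{[2,4-bis(allyloxy)-6-methylbenzoyl]oxy}-2-(benzyloxy)-6-methylbenzoate | C=CCOc1cc(C)c(C(=O)Oc2cc(C)c(C(=O)OCc3ccccc3)c(OCc3ccccc3)c2)c(OCC=C)c1
F4 | step 2 | allyl 4-(2,2-dimethyl-4-oxo-4H-1,3-dioxin-6-yl)-3-oxobutanoate | C=CCOC(=O)CC(=O)CC1=CC(=O)OC(C)(C)O1
F5 | step 2 | allyl 2-acetyl-4-(2,2-dimethyl-4-oxo-4H-1,3-dioxin-6-yl)-3-oxobutanoate | C=CCOC(=O)C(C(C)=O)C(=O)CC1=CC(=O)OC(C)(C)O1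
F6 | step 10 | 2,3,4-trimethoxy-6-methylbenzoyl chloride | COc1cc(C)c(C(=O)Cl)c(OC)c1OC
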